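A small charge of substrate, 20 mM in ochre, and a larger one, 30 mM in violet, each met 1.05 equiv of coupling partner, and I read both runs as fractions of the substrate charged.

| setting | ochre | violet | elm | cedar | birch | larch |
|---|---|---|---|---|---|---|
| substrate | 20 mM | 30 mM | 20 mM (fed, over 50 min) | 20 mM (fed, over 5.0 min) | 20 mM | 20 mM |
| coupling partner | 1.05 equiv | 1.05 equiv | 1.05 equiv | 1.05 equiv | 1.05 equiv | 1.05 equiv (fed, over 50 min) |
| remark | run made earlier | run made earlier | all else is in the flask from the start; the feed brings no volume worth counting | all else is in the flask from the start; the feed brings no volume worth counting | everything together at the start | all else is in the flask from the start; the feed brings no volume worth counting |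
| time |  |  | 4.0 h | 4.0 h | 4.0 h | 4.0 h |

- ochre (time / h: target / %, isomer of the product / %, substrate / %): 0.333: 52.9, 4.0, 41.6; 0.667: 57.9, 4.0, 37.0; 1.00: 58.2, 4.4, 36.8; 1.33: 58.7, 4.9, 35.4; 1.50: 58.2, 4.6, 35.5; 2.00: 58.3, 4.5, 35.5; 2.50: 58.2, 4.3, 35.5
- violet (time / min: target / %, isomer of the product / %, substrate / %): 3.00: 30.1, 2.5, 66.0; 6.00: 43.4, 4.0, 51.8; 10.0: 52.4, 4.2, 42.6; 15.0: 58.6, 4.6, 36.5; 20.0: 61.4, 4.1, 33.1; 25.0: 62.4, 5.0, 29.7

(scatter of a reading: 0.5 percentage points)

- a reading or a percentage of target counts all its forms, free or not

* the best flask by share of target in target plus isomer of the product; "all alike" if 1.5 percentage points covers them all (elm / cedar / birch / larch / all alike)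
* share of target in target plus isomer of the product at the end, elm
* share of target in target plus isomer of the product at the end, cedar
* share of target in target plus isomer of the product at the end, birch
* share of target in target plus isomer of the product at the end, larch

At 19.98 min ochre held 52.9% of target, and violet at 20.0 min held more, 61.4%. Ochre then stood still at 35.5% of substrate, with target and isomer together at 62.5% of the charge, although the partner had been charged in excess. So I took it that something other than the coupling stopped the flask, on a clock of its own, and that violet's coupling, quicker at the larger charge, got further before that clock ran out: 29.7% of substrate at 25.0 min, lower than ochre's.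

The two runs part on how far they go, but not on how the product divides. Pooling the last reading of each, I found target at 92.8%; this share of target in target plus isomer I call the split, the selectivity of the pair of routes. Violet's first reading, taken at its highest concentrations, gave 92.3%, close to that given a scatter of 0.5 percentage points on a small isomer reading. So I read the two routes as having the same total order. I expected feeding to leave the split alone, though substrate and partner were charged near equal in these runs and the partner was not read, which makes elm and larch my less certain flasks. I committed to 92.8% for each flask, and so to all alike.

The forecast gave 92.9%, 92.9%, 92.9% and 92.9% for elm, cedar, birch and larch, and all alike, saying “Feeding will lower conversion, since the catalyst dies during the feed, but the selectivity should stay put”.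

Elm, cedar, birch and larch ended at 92.7%, 92.7%, 92.7% and 92.7%: all alike.

    crystals ⇌ target, rate k1*(cs1 - [target]) while solid is left; crystals form when [target] > cs1 (solubility = 0.510 mM, k = 0.0258 s⁻¹)
    coupling partner → decomposed reagent (k = 7.37 × 10⁻⁴ s⁻¹)
    substrate + coupling partner → second isomer (k = 0.00190 L mol⁻¹ s⁻¹)
    substrate + coupling partner → isomer of the product (k = 0.00663 L mol⁻¹ s⁻¹)
    substrate + coupling partner → target (k = 0.0845 L mol⁻¹ s⁻¹)

In larch at 0.504 h, with the partner still going in, substrate went to target 13 times as fast as to isomer, and the split written as a ratio is 12.9. Elm ended with 69% of its substrate left and birch with 36%, on the same share of target. A neighbour flask like larch, with a quarter of its partner, kept 81.9% of its substrate and showed a share of 92.7%, against the split of 92.8%.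

The earlier runs and the new flask were computed for substances that don't exist.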